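all flasks: gas phase 8.2 mM (held)
- Sunday's: substrate 20 mM; free catalyst 0.05 mol%; run made earlier
- Thursday's: substrate 20 mM; free catalyst 0.075 mol%; run made earlier
- Tuesday's: substrate 30 mM; free catalyst 0.1 mol%; run made earlier
- flask: substrate 20 mM; free catalyst 0.1 mol%; time 8.0 d

| run | time / d | target / % |
|---|---|---|
| Sunday's | 0.625 | 6 |
| Sunday's | 1.04 | 8 |
| Sunday's | 1.67 | 9 |
| Sunday's | 3.00 | 13 |
| Sunday's | 5.00 | 19 |
| Sunday's | 8.00 | 23 |
| Thursday's | 0.500 | 3 |
| Thursday's | 1.67 | 14 |
| Thursday's | 3.00 | 14 |
| Thursday's | 4.00 | 22 |
| Thursday's | 6.00 | 22 |
| Thursday's | 8.00 | 20 |
| Tuesday's | 0.625 | 10 |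
| Tuesday's | 2.08 | 17 |
| Tuesday's | 4.00 | 17 |
| Tuesday's | 6.00 | 15 |
| Tuesday's | 8.00 | 17 |

(scatter of a reading: 2 percentage points)

- blue: doubling the transfer coefficient of the gas phase, all else as stated
- green: doubling the saturation concentration of gas phase, all else as stated
- ochre: doubling the amount of free catalyst, all else as stated

- how much target there is at 8.0 d, in percent of the substrate charged
- the change that raises the amount of target at 8.0 d, in percent of the substrate charged most ("none" if none brings more than 2 percentage points) (blue / green / ochre / none)
- amount of target at 8.0 d, in percent of the substrate charged, after green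

If you follow each mole of substrate through the flask, it stands in one of three columns: substrate left (a, as a fraction of the charge), target (y), or over-reaction product, which is whatever a and y leave. The gas phase is held, so substrate is the limiting reagent. Substrate is lost at a rate proportional to [dissolved gas][free catalyst][substrate], and target is lost at a rate proportional to [free catalyst][target]. Divide one by the other and [free catalyst] cancels, however it decays. With [dissolved gas] steady, the ledger integrates to y = (a^s − a)/(1 − s), and the curve peaks at y = s^(s/(1 − s)), which is a quarter at s = 2. Near there, s ≈ 1/peak − 2.

Thursday's run tops out at a reading of 22 %, with a scatter of 2 percentage points. That reading gives 2.55 for s, the selectivity factor: the rate constant of over-reaction divided by the product of the rate constant of making target and [dissolved gas].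

My own reckoning puts this flask on Thursday's curve, with the same substrate and the same held gas phase, and an estimated ceiling of 21.5 %. Its loading of 0.1 mol% carries it further along that curve, so I expect just under the ceiling. Ochre moves it further along the same curve, while green, if [dissolved gas] follows, takes s to 1.27 and the estimated ceiling to 32.5 %. Blue leaves the saturation, and with it the steady [dissolved gas] and s, as they are, so I choose green.

The forecast says 19 %, green and 30 %, on the ground that “more dissolved gas favours formation over over-reaction”.

The flask gives 20.0 %, and green is best, reaching 24.6 %.

    substrate + dissolved gas + free catalyst → free catalyst + target (k = 74000 /M²/h)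
    free catalyst → spent catalyst (k = 0.0110 /h)
    free catalyst + target → free catalyst + over-reaction product (k = 1500 /M/h)
    gas phase ⇌ dissolved gas, rate k4*(csat - [dissolved gas]) (kL = 0.160 /h)

At 8.00 d this flask makes target at 0.862 of the rate at which it uses target up. So the flask stands past its peak, with target at 20.8 % at 4.00 d and 20.0 % at 8.00 d. Its 43.1 % of substrate left puts the curve at 20.3 %. The neighbour with 0.025 mol% keeps 80.2 % of its substrate, where the curve reads 15.0 % and the neighbour holds 15.0 %.

The earlier runs and the new flask come from a simulation with constants of no real substance; scatter was added.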